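The isoflavone is opened at O1–C2/C2–C3 and at C4–C4a, leaving ring A as a hexasubstituted phloroglucinol that is assembled, not prenylated. A Danheiser benzannulation of a cyclobutenone with a siloxyalkyne forges C7–C8, C8a–C4a and C6–C7 in one heating. It exploits the ring A pattern in which the prenylated carbons C6 and C8 each sit between two oxygens (O5/O7 and O7/O8a): both prenyls arrive on carbon, the three oxygens emerge differentiated (O7–H, O5–Et, O8a–Si) and C4a–H is the only open ring position. The precursors are racemic 3-ethoxy-4-prenylcyclobutenone and a prenyl-substituted triisopropylsiloxyalkyne.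

Key step: step 4

Remarks on the chemistry:
- Ring atoms carry isoflavone numbers (O1, C2, C3, C4, C4a, C5–C8, C8a; ring B primed), also in the ring A intermediates. Prenyl = 3-methylbut-2-enyl, MOM = methoxymethyl, TIPS = triisopropylsilyl.
- The target is achiral. The stereocentres of the cyclobutenone and of two transient annulation intermediates are racemic and vanish on aromatisation.
- The structures of both annulation partners and of the annulation product were traced atom by atom through the mechanism of step 4 and needed no correction.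
- Both partners are kept as they are. C4a lies between OEt and the bulky OTIPS group, which shields it from directed lithiation, so it is brominated and metalated by halogen–lithium exchange.

Step 1
Reactants: 1 5-methylhex-4-enoic acid
Product: 2 5-methylhex-4-enoyl chloride
Conditions: (COCl)2, cat. DMF, CH2Cl2, 0 °C → rt; volatiles removed, used crude
Reagents that add atoms: oxalyl chloride, ClC(=O)C(=O)Cl
Why: Acid chloride formation through the catalytic chloroiminium species; the gaseous by-products leave and the isolated trisubstituted alkene should not add HCl in the short contact time.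

Step 2
Reactants: 2 5-methylhex-4-enoyl chloride; 3 ethoxyacetylene
Product: 5 3-ethoxy-4-(3-methylbut-2-enyl)cyclobut-2-en-1-one (racemic), via prenylketene 4 (not isolated)
Conditions: Et3N, excess 3, Et2O/hexanes, slow addition of 2, rt → 35 °C
Reagents that add atoms: none
Why: Dehydrochlorination gives aldoketene 4, which is trapped in a ketene–alkoxyalkyne [2+2] cycloaddition; the nucleophilic CH terminus of 3 bonds to the ketene carbonyl carbon, so ethoxy ends at C3 and prenyl at C4, whose racemic stereocentre is later erased.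

Step 3
Reactants: 6 ethyl 4-methylpent-3-enoate; 7 chlorotriisopropylsilane
Product: 10 5-methyl-1-(triisopropylsilyloxy)hex-4-en-1-yne, via dibromo enolate 8 (not isolated), via lithium ynolate 9 (not isolated)
Conditions: CH2Br2, LiTMP (preformed), THF, −78 °C; 6; then n-BuLi, −78 °C → rt; then 7, −78 °C → rt
Reagents that add atoms: dibromomethane, BrCBr
Why: Kowalski homologation: LiCHBr2 adds to the ester faster than it enolises it at −78 °C, enolate 8 undergoes bromine–lithium exchange and 1,2-migration of the prenyl group to ynolate 9, and the bulky silyl chloride captures 9 on oxygen.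

Step 4
Reactants: 5 3-ethoxy-4-(3-methylbut-2-enyl)cyclobut-2-en-1-one (racemic); 10 5-methyl-1-(triisopropylsilyloxy)hex-4-en-1-yne
Product: 15 3-ethoxy-2,6-bis(3-methylbut-2-enyl)-5-(triisopropylsilyloxy)phenol, via vinylketene 11 (not isolated), via vinylcyclobutenone 12 (not isolated), via dienylketene 13 (not isolated), via cyclohexadienone 14 (not isolated)
Conditions: 10 (1.3 equiv), toluene, 80 → 110 °C, Ar, sealed tube
Reagents that add atoms: none
Why: Thermal conrotatory 4π opening of 5 gives vinylketene 11 (prenylmethyl turning outward), which adds ynol ether 10 in a [2+2] cycloaddition to give 12; a second 4π opening to dienylketene 13 and 6π electrocyclisation give dienone 14, which tautomerises to phenol 15. This is the Danheiser benzannulation of a cyclobutenone with a siloxyalkyne. Ring A closes by the thermal disrotatory 6π electrocyclisation of 13, which forms C6–C7, after the [2+2] step has made C7–C8 and C8a–C4a. The stereocentres of 5, 12 and 14 are racemic and all disappear on aromatisation, so the product has none and no stereocontrol is needed. The selectivity required is regiochemical: the alkyne carbon remote from oxygen must bond to the ketene carbonyl carbon, which the polarisation of the ynol ether and the electrophilic ketene carbon secure, placing prenyl ortho and OTIPS meta to the new hydroxyl. The excess of 10 keeps ketene 11 from acylating the phenol formed.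

Step 5
Reactants: 15 3-ethoxy-2,6-bis(3-methylbut-2-enyl)-5-(triisopropylsilyloxy)phenol
Product: 16 [5-ethoxy-3-(methoxymethoxy)-2,4-bis(3-methylbut-2-enyl)phenoxy]triisopropylsilane
Conditions: NaH, MOMCl, THF/DMF, 0 °C → rt
Reagents that add atoms: chloromethyl methyl ether, COCCl
Why: Williamson O-alkylation of the sodium phenoxide; the small electrophile reaches O7 between two prenyl groups and the aryl silyl ether is inert to NaH.

Step 6
Reactants: 16 [5-ethoxy-3-(methoxymethoxy)-2,4-bis(3-methylbut-2-enyl)phenoxy]triisopropylsilane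
Product: 17 [2-bromo-3-ethoxy-5-(methoxymethoxy)-4,6-bis(3-methylbut-2-enyl)phenoxy]triisopropylsilane
Conditions: NBS (1.0 equiv), DMF, −40 → 0 °C, dark
Reagents that add atoms: N-bromosuccinimide, BrN1C(=O)CCC1=O
Why: Electrophilic aromatic bromination: C4a–H is the only ring hydrogen and is ortho/para to three oxygen donors, so it should outpace the isolated trisubstituted alkenes towards NBS in a polar medium without light.

Step 7
Reactants: 18 2,4-dihydroxybenzaldehyde; 19 prenyl bromide (1-bromo-3-methylbut-2-ene)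
Product: 20 2,4-dihydroxy-3-(3-methylbut-2-enyl)benzaldehyde
Conditions: KOH, H2O, rt; chromatography
Reagents that add atoms: none
Why: Nuclear C-prenylation of the phenoxide in water, a known reaction of this aldehyde that favours the carbon between the two oxygens; O-prenyl and C5 isomers are separated.

Step 8
Reactants: 20 2,4-dihydroxy-3-(3-methylbut-2-enyl)benzaldehyde
Product: 21 2-hydroxy-4-(methoxymethoxy)-3-(3-methylbut-2-enyl)benzaldehyde
Conditions: MOMCl, K2CO3, acetone, rt
Reagents that add atoms: chloromethyl methyl ether, COCCl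
Why: Selective Williamson etherification: the 2-hydroxyl is held in a hydrogen bond to the aldehyde, so the weak base alkylates only the 4-hydroxyl.

Step 9
Reactants: 21 2-hydroxy-4-(methoxymethoxy)-3-(3-methylbut-2-enyl)benzaldehyde
Product: 22 2-methoxy-4-(methoxymethoxy)-3-(3-methylbut-2-enyl)benzaldehyde
Conditions: MeI, K2CO3, DMF, 40 °C
Reagents that add atoms: iodomethane, CI
Why: Williamson O-methylation under conditions forcing enough for the chelated hydroxyl and harmless to the MOM ether and the prenyl group.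

Step 10
Reactants: 22 2-methoxy-4-(methoxymethoxy)-3-(3-methylbut-2-enyl)benzaldehyde
Product: 24 2-[2-methoxy-4-(methoxymethoxy)-3-(3-methylbut-2-enyl)phenyl]acetonitrile, via formamido vinyl sulfone 23 (not isolated)
Conditions: TosMIC, KOt-Bu, DME, −40 °C; then MeOH, 65 °C
Reagents that add atoms: p-toluenesulfonylmethyl isocyanide (TosMIC), Cc1ccc(cc1)S(=O)(=O)C[N+]#[C-]
Why: Van Leusen reductive cyanation: the TosMIC anion adds to the aldehyde to give 23, methanolysis removes the formyl group and loss of sulfinate gives the homologous nitrile under basic conditions that spare MOM and prenyl.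

Step 11
Reactants: 24 2-[2-methoxy-4-(methoxymethoxy)-3-(3-methylbut-2-enyl)phenyl]acetonitrile
Product: 25 2-[2-methoxy-4-(methoxymethoxy)-3-(3-methylbut-2-enyl)phenyl]acetic acid
Conditions: KOH, EtOH/H2O, reflux; then 1 M HCl to pH 4, 0 °C
Reagents that add atoms: water, O; potassium hydroxide, [K+].[OH-]
Why: Alkaline nitrile hydrolysis, to which the MOM ether and the isolated alkene are inert; the brief cold acidification stops at pH 4.

Step 12
Reactants: 25 2-[2-methoxy-4-(methoxymethoxy)-3-(3-methylbut-2-enyl)phenyl]acetic acid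
Product: 27 N-methoxy-N-methyl-2-[2-methoxy-4-(methoxymethoxy)-3-(3-methylbut-2-enyl)phenyl]acetamide, via acyl imidazole 26 (not isolated)
Conditions: CDI, THF, rt; then MeNHOMe, rt
Reagents that add atoms: N,O-dimethylhydroxylamine, CNOC
Why: Amide formation through the acyl imidazole under neutral conditions gives the Weinreb amide without touching the acid-sensitive groups.

Step 13
Reactants: 17 [2-bromo-3-ethoxy-5-(methoxymethoxy)-4,6-bis(3-methylbut-2-enyl)phenoxy]triisopropylsilane; 27 N-methoxy-N-methyl-2-[2-methoxy-4-(methoxymethoxy)-3-(3-methylbut-2-enyl)phenyl]acetamide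
Product: 29 1-[2-ethoxy-4-(methoxymethoxy)-3,5-bis(3-methylbut-2-enyl)-6-(triisopropylsilyloxy)phenyl]-2-[2-methoxy-4-(methoxymethoxy)-3-(3-methylbut-2-enyl)phenyl]ethanone, via aryllithium 28 (not isolated)
Conditions: t-BuLi (2.0 equiv), Et2O, −78 °C; then 27 in THF, −78 → −20 °C; aq. NH4Cl
Reagents that add atoms: none
Why: Bromine–lithium exchange metalates C4a site-specifically at a temperature where neither silyl migration nor benzylic deprotonation should compete, and the Weinreb ketone synthesis stops at the ketone through the chelated adduct, forming C4a–C4.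

Step 14
Reactants: 29 1-[2-ethoxy-4-(methoxymethoxy)-3,5-bis(3-methylbut-2-enyl)-6-(triisopropylsilyloxy)phenyl]-2-[2-methoxy-4-(methoxymethoxy)-3-(3-methylbut-2-enyl)phenyl]ethanone
Product: 30 1-[2-ethoxy-6-hydroxy-4-(methoxymethoxy)-3,5-bis(3-methylbut-2-enyl)phenyl]-2-[2-methoxy-4-(methoxymethoxy)-3-(3-methylbut-2-enyl)phenyl]ethanone
Conditions: TBAF, AcOH, THF, 0 °C
Reagents that add atoms: none
Why: Fluoride desilylation of the aryl silyl ether ortho to the ketone, buffered so that the acidic benzylic methylene is not deprotonated; MOM, ethyl and prenyl groups are untouched.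

Step 15
Reactants: 30 1-[2-ethoxy-6-hydroxy-4-(methoxymethoxy)-3,5-bis(3-methylbut-2-enyl)phenyl]-2-[2-methoxy-4-(methoxymethoxy)-3-(3-methylbut-2-enyl)phenyl]ethanone
Product: 32 5-ethoxy-7-(methoxymethoxy)-3-[2-methoxy-4-(methoxymethoxy)-3-(3-methylbut-2-enyl)phenyl]-6,8-bis(3-methylbut-2-enyl)chromen-4-one, via enaminone 31 (not isolated)
Conditions: DMF-DMA, toluene, 90 °C
Reagents that add atoms: N,N-dimethylformamide dimethyl acetal, COC(OC)N(C)C
Why: Isoflavone synthesis from a 2-hydroxydeoxybenzoin: the amide acetal condenses at the active methylene to give enaminone 31, and O8a adds to the enamine carbon with loss of dimethylamine, closing ring C without acid or oxidant.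

Step 16
Reactants: 32 5-ethoxy-7-(methoxymethoxy)-3-[2-methoxy-4-(methoxymethoxy)-3-(3-methylbut-2-enyl)phenyl]-6,8-bis(3-methylbut-2-enyl)chromen-4-one
Product: 33 5,7-dihydroxy-3-[4-hydroxy-2-methoxy-3-(3-methylbut-2-enyl)phenyl]-6,8-bis(3-methylbut-2-enyl)chromen-4-one (CNP0331360.0)
Conditions: BCl3 (excess), 2,6-di-tert-butylpyridine, CH2Cl2, −78 → −10 °C; cold aq. NaHCO3
Reagents that add atoms: none
Why: Lewis acid ether cleavage: BCl3 opens both MOM acetals and, by chloride attack on the ethyl carbon within the O5–B–O=C4 chelate, the peri ether, while the unchelated 2'-methyl ether reacts far more slowly; no protic acid forms before the buffered quench and the hindered pyridine traps adventitious HCl, which should protect the three prenyl groups.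

Compound list
1 | 5-methylhex-4-enoic acid | CC(C)=CCCC(=O)O | starting material
2 | 5-methylhex-4-enoyl chloride | CC(C)=CCCC(=O)Cl | intermediate
3 | ethoxyacetylene | CCOC#C | starting material
4 | prenylketene (5-methylhexa-1,4-dien-1-one) | CC(C)=CCC=C=O | intermediate (not isolated)
5 | 3-ethoxy-4-(3-methylbut-2-enyl)cyclobut-2-en-1-one, racemic | CCOC1=CC(=O)C1CC=C(C)C | intermediate
6 | ethyl 4-methylpent-3-enoate | CCOC(=O)CC=C(C)C | starting material
7 | chlorotriisopropylsilane | CC(C)[Si](Cl)(C(C)C)C(C)C | starting material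
8 | lithium 1,1-dibromo-5-methylhexa-1,4-dien-2-olate | [Li+].[O-]C(CC=C(C)C)=C(Br)Br | intermediate (not isolated)
9 | lithium 5-methylhex-4-en-1-yn-1-olate | [Li+].[O-]C#CCC=C(C)C | intermediate (not isolated)
10 | 5-methyl-1-(triisopropylsilyloxy)hex-4-en-1-yne | CC(C)=CCC#CO[Si](C(C)C)(C(C)C)C(C)C | intermediate
11 | (3Z)-3-ethoxy-7-methylocta-1,3,6-trien-1-one | O=C=C/C(OCC)=C/CC=C(C)C | intermediate (not isolated)
12 | 4-[(1Z)-1-ethoxy-5-methylhexa-1,4-dienyl]-2-(3-methylbut-2-enyl)-3-(triisopropylsilyloxy)cyclobut-2-en-1-one, racemic | O=C1C(CC=C(C)C)=C(O[Si](C(C)C)(C(C)C)C(C)C)C1/C(OCC)=C/CC=C(C)C | intermediate (not isolated)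
13 | (3E,5Z)-5-ethoxy-9-methyl-2-(3-methylbut-2-enyl)-3-(triisopropylsilyloxy)deca-1,3,5,8-tetraen-1-one | O=C=C(CC=C(C)C)/C(O[Si](C(C)C)(C(C)C)C(C)C)=C\C(OCC)=C\CC=C(C)C | intermediate (not isolated)
14 | 5-ethoxy-2,6-bis(3-methylbut-2-enyl)-3-(triisopropylsilyloxy)cyclohexa-2,4-dien-1-one, racemic | O=C1C(CC=C(C)C)=C(O[Si](C(C)C)(C(C)C)C(C)C)C=C(OCC)C1CC=C(C)C | intermediate (not isolated)
15 | 3-ethoxy-2,6-bis(3-methylbut-2-enyl)-5-(triisopropylsilyloxy)phenol | Oc1c(CC=C(C)C)c(O[Si](C(C)C)(C(C)C)C(C)C)cc(OCC)c1CC=C(C)C | intermediate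
16 | [5-ethoxy-3-(methoxymethoxy)-2,4-bis(3-methylbut-2-enyl)phenoxy]triisopropylsilane | COCOc1c(CC=C(C)C)c(O[Si](C(C)C)(C(C)C)C(C)C)cc(OCC)c1CC=C(C)C | intermediate
17 | [2-bromo-3-ethoxy-5-(methoxymethoxy)-4,6-bis(3-methylbut-2-enyl)phenoxy]triisopropylsilane | COCOc1c(CC=C(C)C)c(O[Si](C(C)C)(C(C)C)C(C)C)c(Br)c(OCC)c1CC=C(C)C | intermediate
18 | 2,4-dihydroxybenzaldehyde | O=Cc1ccc(O)cc1O | starting material
19 | prenyl bromide (1-bromo-3-methylbut-2-ene) | CC(C)=CCBr | starting material
20 | 2,4-dihydroxy-3-(3-methylbut-2-enyl)benzaldehyde | O=Cc1ccc(O)c(CC=C(C)C)c1O | intermediate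
21 | 2-hydroxy-4-(methoxymethoxy)-3-(3-methylbut-2-enyl)benzaldehyde | O=Cc1ccc(OCOC)c(CC=C(C)C)c1O | intermediate
22 | 2-methoxy-4-(methoxymethoxy)-3-(3-methylbut-2-enyl)benzaldehyde | O=Cc1ccc(OCOC)c(CC=C(C)C)c1OC | intermediate
23 | N-{2-[2-methoxy-4-(methoxymethoxy)-3-(3-methylbut-2-enyl)phenyl]-1-tosylethenyl}formamide, alkene geometry not defined (either isomer reacts on) | O=CNC(=Cc1ccc(OCOC)c(CC=C(C)C)c1OC)S(=O)(=O)c1ccc(C)cc1 | intermediate (not isolated)
24 | 2-[2-methoxy-4-(methoxymethoxy)-3-(3-methylbut-2-enyl)phenyl]acetonitrile | N#CCc1ccc(OCOC)c(CC=C(C)C)c1OC | intermediate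
25 | 2-[2-methoxy-4-(methoxymethoxy)-3-(3-methylbut-2-enyl)phenyl]acetic acid | OC(=O)Cc1ccc(OCOC)c(CC=C(C)C)c1OC | intermediate
26 | 1-(imidazol-1-yl)-2-[2-methoxy-4-(methoxymethoxy)-3-(3-methylbut-2-enyl)phenyl]ethanone | O=C(Cc1ccc(OCOC)c(CC=C(C)C)c1OC)n1ccnc1 | intermediate (not isolated)
27 | N-methoxy-N-methyl-2-[2-methoxy-4-(methoxymethoxy)-3-(3-methylbut-2-enyl)phenyl]acetamide | CON(C)C(=O)Cc1ccc(OCOC)c(CC=C(C)C)c1OC | intermediate
28 | [2-ethoxy-4-(methoxymethoxy)-3,5-bis(3-methylbut-2-enyl)-6-(triisopropylsilyloxy)phenyl]lithium | COCOc1c(CC=C(C)C)c(O[Si](C(C)C)(C(C)C)C(C)C)c([Li])c(OCC)c1CC=C(C)C | intermediate (not isolated)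
29 | 1-[2-ethoxy-4-(methoxymethoxy)-3,5-bis(3-methylbut-2-enyl)-6-(triisopropylsilyloxy)phenyl]-2-[2-methoxy-4-(methoxymethoxy)-3-(3-methylbut-2-enyl)phenyl]ethanone | COCOc1c(CC=C(C)C)c(O[Si](C(C)C)(C(C)C)C(C)C)c(C(=O)Cc2ccc(OCOC)c(CC=C(C)C)c2OC)c(OCC)c1CC=C(C)C | intermediate
30 | 1-[2-ethoxy-6-hydroxy-4-(methoxymethoxy)-3,5-bis(3-methylbut-2-enyl)phenyl]-2-[2-methoxy-4-(methoxymethoxy)-3-(3-methylbut-2-enyl)phenyl]ethanone | COCOc1c(CC=C(C)C)c(O)c(C(=O)Cc2ccc(OCOC)c(CC=C(C)C)c2OC)c(OCC)c1CC=C(C)C | intermediate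
31 | 3-(dimethylamino)-1-[2-ethoxy-6-hydroxy-4-(methoxymethoxy)-3,5-bis(3-methylbut-2-enyl)phenyl]-2-[2-methoxy-4-(methoxymethoxy)-3-(3-methylbut-2-enyl)phenyl]prop-2-en-1-one, alkene geometry not defined (either isomer cyclises) | COCOc1c(CC=C(C)C)c(O)c(C(=O)C(=CN(C)C)c2ccc(OCOC)c(CC=C(C)C)c2OC)c(OCC)c1CC=C(C)C | intermediate (not isolated)
32 | 5-ethoxy-7-(methoxymethoxy)-3-[2-methoxy-4-(methoxymethoxy)-3-(3-methylbut-2-enyl)phenyl]-6,8-bis(3-methylbut-2-enyl)chromen-4-one | COc1c(-c2coc3c(CC=C(C)C)c(OCOC)c(CC=C(C)C)c(OCC)c3c2=O)ccc(OCOC)c1CC=C(C)C | intermediate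
33 | 5,7-dihydroxy-3-[4-hydroxy-2-methoxy-3-(3-methylbut-2-enyl)phenyl]-6,8-bis(3-methylbut-2-enyl)chromen-4-one | COc1c(-c2coc3c(CC=C(C)C)c(O)c(CC=C(C)C)c(O)c3c2=O)ccc(O)c1CC=C(C)C | target

Total step count: 16. Longest linear sequence: 10 steps (18 → 33 through steps 7–12 and 13–16).

Steps most likely to fail

1. Step 4. The vinylogous-ester cyclobutenone may open too slowly, so that the siloxyalkyne decomposes or the ketene dimerises or acylates the product before the cascade is complete. The fallback builds the same ring A pattern by three directed ortho-lithiations. It sets out from prenyl bromide 19 and Weinreb amide 27, together with purchased phloroglucinol, and comes back at hydroxy ketone 30. Phloroglucinol is mono-ethylated (EtOH, HCl) to 5-ethoxybenzene-1,3-diol F1 and protected (MOMCl, i-Pr2NEt) as 1-ethoxy-3,5-bis(methoxymethoxy)benzene F2. Lithiation between the two MOM ethers (n-BuLi, THF, 0 °C) and alkylation with 19 should give 5-ethoxy-1,3-bis(methoxymethoxy)-2-(3-methylbut-2-enyl)benzene F3. A second lithiation between OEt and OMOM (the two sites are equivalent) and 19 should give 1-ethoxy-3,5-bis(methoxymethoxy)-2,4-bis(3-methylbut-2-enyl)benzene F4. Lithiation of the last ring hydrogen, now flanked by OEt and OMOM, and addition to 27 should give the MOM-protected ketone F5. Chelation-controlled cleavage of the MOM ether ortho to the carbonyl (MgBr2·OEt2, Et2O) then delivers 30.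

2. Step 16. While three ethers are cleaved at once, a prenyl double bond may be protonated and cyclise onto a neighbouring oxygen (chroman formation) or add HCl. The fallback unmasks in two stages, keeping the phenols that lie next to prenyl groups capped for as long as possible. It sets out from 32 and comes back at 33. The peri ethyl ether alone is cleaved by iodide under magnesium chelation (MgI2·OEt2, THF/toluene, 60 °C) to 5-hydroxy-7-(methoxymethoxy)-3-[2-methoxy-4-(methoxymethoxy)-3-(3-methylbut-2-enyl)phenyl]-6,8-bis(3-methylbut-2-enyl)chromen-4-one F6. Its two MOM ethers are then hydrolysed with dilute HCl in MeOH at rt to 40 °C, the protic conditions commonly used for MOM-protected prenylated phenols.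

3. Step 6. Bromonium formation at the prenyl double bonds or over-bromination may compete with substitution at C4a; the fallback also bypasses step 13, where the Weinreb amide might enolise. It forms the C4a–C bond by phenoxide-directed formylation, sets out from 16 and aldehyde 22 and comes back at 30. TBAF removes the silyl group of 16 to give 5-ethoxy-3-(methoxymethoxy)-2,4-bis(3-methylbut-2-enyl)phenol F7. Casnati–Skattebøl formylation (MgCl2, Et3N, paraformaldehyde, MeCN, reflux) can only occur at C4a and should give 6-ethoxy-2-hydroxy-4-(methoxymethoxy)-3,5-bis(3-methylbut-2-enyl)benzaldehyde F8. Aldehyde 22 is reduced (NaBH4, MeOH) to [2-methoxy-4-(methoxymethoxy)-3-(3-methylbut-2-enyl)phenyl]methanol F9, converted (MsCl, Et3N, LiCl) to 1-(chloromethyl)-2-methoxy-4-(methoxymethoxy)-3-(3-methylbut-2-enyl)benzene F10 and then (Mg, THF, 0 °C) to [2-methoxy-4-(methoxymethoxy)-3-(3-methylbut-2-enyl)benzyl]magnesium chloride F11. F8, deprotonated beforehand with i-PrMgCl, adds F11 to give 1-[2-ethoxy-6-hydroxy-4-(methoxymethoxy)-3,5-bis(3-methylbut-2-enyl)phenyl]-2-[2-methoxy-4-(methoxymethoxy)-3-(3-methylbut-2-enyl)phenyl]ethanol F12 (racemic), whose benzylic alcohol is oxidised (MnO2, CH2Cl2, or Dess–Martin periodinane) to 30.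

Further compounds
F1 | step 4 | 5-ethoxybenzene-1,3-diol | CCOc1cc(O)cc(O)c1
F2 | step 4 | 1-ethoxy-3,5-bis(methoxymethoxy)benzene | CCOc1cc(OCOC)cc(OCOC)c1
F3 | step 4 | 5-ethoxy-1,3-bis(methoxymethoxy)-2-(3-methylbut-2-enyl)benzene | CCOc1cc(OCOC)c(CC=C(C)C)c(OCOC)c1
F4 | step 4 | 1-ethoxy-3,5-bis(methoxymethoxy)-2,4-bis(3-methylbut-2-enyl)benzene | CCOc1cc(OCOC)c(CC=C(C)C)c(OCOC)c1CC=C(C)C
F5 | step 4 | 1-[2-ethoxy-4,6-bis(methoxymethoxy)-3,5-bis(3-methylbut-2-enyl)phenyl]-2-[2-methoxy-4-(methoxymethoxy)-3-(3-methylbut-2-enyl)phenyl]ethanone | CCOc1c(C(=O)Cc2ccc(OCOC)c(CC=C(C)C)c2OC)c(OCOC)c(CC=C(C)C)c(OCOC)c1CC=C(C)C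
F6 | step 16 | 5-hydroxy-7-(methoxymethoxy)-3-[2-methoxy-4-(methoxymethoxy)-3-(3-methylbut-2-enyl)phenyl]-6,8-bis(3-methylbut-2-enyl)chromen-4-one | COc1c(-c2coc3c(CC=C(C)C)c(OCOC)c(CC=C(C)C)c(O)c3c2=O)ccc(OCOC)c1CC=C(C)C
F7 | step 6 | 5-ethoxy-3-(methoxymethoxy)-2,4-bis(3-methylbut-2-enyl)phenol | COCOc1c(CC=C(C)C)c(O)cc(OCC)c1CC=C(C)C
F8 | step 6 | 6-ethoxy-2-hydroxy-4-(methoxymethoxy)-3,5-bis(3-methylbut-2-enyl)benzaldehyde | COCOc1c(CC=C(C)C)c(O)c(C=O)c(OCC)c1CC=C(C)C
F9 | step 6 | [2-methoxy-4-(methoxymethoxy)-3-(3-methylbut-2-enyl)phenyl]methanol | OCc1ccc(OCOC)c(CC=C(C)C)c1OC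
F10 | step 6 | 1-(chloromethyl)-2-methoxy-4-(methoxymethoxy)-3-(3-methylbut-2-enyl)benzene | ClCc1ccc(OCOC)c(CC=C(C)C)c1OC
F11 | step 6 | [2-methoxy-4-(methoxymethoxy)-3-(3-methylbut-2-enyl)benzyl]magnesium chloride | Cl[Mg]Cc1ccc(OCOC)c(CC=C(C)C)c1OC
F12 | step 6 | 1-[2-ethoxy-6-hydroxy-4-(methoxymethoxy)-3,5-bis(3-methylbut-2-enyl)phenyl]-2-[2-methoxy-4-(methoxymethoxy)-3-(3-methylbut-2-enyl)phenyl]ethanol, racemic | COCOc1c(CC=C(C)C)c(O)c(C(O)Cc2ccc(OCOC)c(CC=C(C)C)c2OC)c(OCC)c1CC=C(C)C
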